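The ester is disconnected between C3 and C4 of its 19-(2-furyl)nonadeca-5,7-diynoyl chain. C3 lies β to the ester carbonyl C1, a homoenolate position, and C4 is propargylic to the C5≡C6–C7≡C8 diyne; the key step exploits exactly this pairing. A nickel-catalysed Negishi C(sp3)–C(sp3) coupling joins a β-zincio propanoate, already esterified with the complete 21-(2-furyl)henicosa-14,16-diyn-1-ol, to a furyl-terminated penta-2,4-diynyl bromide, so the last operation delivers the whole skeleton with the ester, both furan rings and both diynes in place. The precursors are the 3-iodopropanoate of the diynol and 2-(16-bromohexadeca-12,14-diynyl)furan; each diyne comes from a Cadiot–Chodkiewicz coupling.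

Key step: step 13

Remark on the chemistry: the target has no stereocentre and no stereogenic double bond, so it is achiral and no step needs stereocontrol.

Step 1
Reactants: 1 furan; 2 1-bromo-4-chlorobutane
Product: 4 2-(4-chlorobutyl)furan, via 2-furyllithium 3 (not isolated)
Conditions: n-BuLi, THF, 0 °C; then 2, 0 °C → rt
Reagents that add atoms: none
Why: α-Lithiation of furan at C2 followed by SN2 alkylation at the C–Br end of the dihalide, bromide being the better leaving group, should leave the C–Cl bond for step 2.

Step 2
Reactants: 4 2-(4-chlorobutyl)furan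
Product: 5 2-(hex-5-yn-1-yl)furan
Conditions: LiC≡CH·H2NCH2CH2NH2, NaI (cat.), DMSO, rt
Reagents that add atoms: lithium acetylide–ethylenediamine complex, [Li]C#C.NCCN
Why: SN2 alkylation of lithium acetylide by the primary chloride (iodide catalysis in DMSO) should install the terminal alkyne, the acetylide being too weak a base to metalate the furan.

Step 3
Reactants: 6 prop-2-yn-1-ol; 7 1-bromododecane
Product: 9 pentadec-2-yn-1-ol, via dilithiated prop-2-yn-1-ol 8 (not isolated)
Conditions: n-BuLi (2 equiv), THF–DMPU, −78 → 0 °C; then 7, 0 °C → rt; H2O
Reagents that add atoms: none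
Why: Acetylide alkylation: in the O,C-dilithio species the acetylide carbon is far more nucleophilic than the alkoxide, so SN2 reaction with the primary bromide should give the C-alkylated 2-alkyn-1-ol.

Step 4
Reactants: 9 pentadec-2-yn-1-ol
Product: 10 pentadec-14-yn-1-ol
Conditions: NaH, H2N(CH2)3NH2, 70 °C; then 9, 55 °C; H2O
Reagents that add atoms: none
Why: Alkyne zipper reaction: sodium 3-aminopropylamide should move the triple bond along the chain through allenic intermediates, driven by irreversible formation of the terminal acetylide at the end remote from the alkoxide.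

Step 5
Reactants: 10 pentadec-14-yn-1-ol
Product: 11 15-bromopentadec-14-yn-1-ol
Conditions: NBS, AgNO3 (cat.), acetone, rt
Reagents that add atoms: N-bromosuccinimide, O=C1CCC(=O)N1Br
Why: Silver-catalysed electrophilic bromination of the terminal alkyne through its silver acetylide should give the 1-bromoalkyne without touching the primary alcohol.

Step 6
Reactants: 11 15-bromopentadec-14-yn-1-ol; 5 2-(hex-5-yn-1-yl)furan
Product: 12 21-(furan-2-yl)henicosa-14,16-diyn-1-ol
Conditions: CuCl (cat.), NH2OH·HCl, n-BuNH2, H2O–MeOH–THF, 0 °C → rt
Reagents that add atoms: none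
Why: Cadiot–Chodkiewicz coupling of the copper(I) acetylide of 5 with bromoalkyne 11 should give the unsymmetrical 1,3-diyne, with hydroxylamine holding copper at +1 against Glaser homocoupling and the bromine placed on the furan-free partner so that NBS never meets a furan ring.

Step 7
Reactants: 12 21-(furan-2-yl)henicosa-14,16-diyn-1-ol; 13 3-iodopropanoic acid
Product: 14 21-(furan-2-yl)henicosa-14,16-diyn-1-yl 3-iodopropanoate
Conditions: DCC, DMAP (cat.), CH2Cl2, 0 °C
Reagents that add atoms: none
Why: Steglich esterification through the O-acylisourea and acylpyridinium ion, run cold with little DMAP, should acylate the primary alcohol before E1cB loss of HI from the β-iodo acyl unit can compete.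

Step 8
Reactants: 15 2-bromofuran; 16 1,11-dibromoundecane
Product: 18 2-(11-bromoundecyl)furan, via 2-furylmagnesium bromide 17 (not isolated)
Conditions: Mg turnings, I2 (cat.), THF, rt → 40 °C; then 16 (3 equiv), Li2CuCl4 (cat.), THF, −10 °C → rt
Reagents that add atoms: none
Why: Magnesium insertion into the C2–Br bond should give the furyl Grignard reagent, and copper-catalysed (Kochi-type) C(sp2)–C(sp3) coupling with a primary alkyl bromide, run with an excess of the symmetrical dibromide, should favour monosubstitution over double substitution.

Step 9
Reactants: 18 2-(11-bromoundecyl)furan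
Product: 19 2-(tridec-12-yn-1-yl)furan
Conditions: LiC≡CH·H2NCH2CH2NH2, DMSO, rt
Reagents that add atoms: lithium acetylide–ethylenediamine complex, [Li]C#C.NCCN
Why: SN2 alkylation of lithium acetylide by the primary bromide in DMSO should give the terminal alkyne, as in step 2.

Step 10
Reactants: 6 prop-2-yn-1-ol
Product: 20 3-bromoprop-2-yn-1-ol
Conditions: NBS, AgNO3 (cat.), acetone, rt
Reagents that add atoms: N-bromosuccinimide, O=C1CCC(=O)N1Br
Why: Silver-catalysed bromination of the terminal alkyne through the silver acetylide should give the bromoalkyne, as in step 5.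

Step 11
Reactants: 19 2-(tridec-12-yn-1-yl)furan; 20 3-bromoprop-2-yn-1-ol
Product: 21 16-(furan-2-yl)hexadeca-2,4-diyn-1-ol
Conditions: CuCl (cat.), NH2OH·HCl, n-BuNH2, H2O–MeOH–THF, 0 °C → rt
Reagents that add atoms: none
Why: Cadiot–Chodkiewicz coupling of the copper(I) acetylide of 19 with the bromoalkyne should give the unsymmetrical diynol, the free propargylic alcohol and the furan being inert to the aqueous amine medium.

Step 12
Reactants: 21 16-(furan-2-yl)hexadeca-2,4-diyn-1-ol
Product: 22 2-(16-bromohexadeca-12,14-diyn-1-yl)furan
Conditions: CBr4, PPh3, CH2Cl2, 0 °C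
Reagents that add atoms: carbon tetrabromide, BrC(Br)(Br)Br
Why: Appel reaction: bromide should displace the alkoxyphosphonium ion by SN2 at the primary propargylic carbon under neutral conditions that the furan and the diyne tolerate.

Step 13
Reactants: 14 21-(furan-2-yl)henicosa-14,16-diyn-1-yl 3-iodopropanoate; 22 2-(16-bromohexadeca-12,14-diyn-1-yl)furan
Product: 24 21-(furan-2-yl)henicosa-14,16-diyn-1-yl 19-(furan-2-yl)nonadeca-5,7-diynoate, via β-zincio ester 23 (not isolated)
Conditions: Zn dust, I2 (cat.), DMA, rt; then 22, NiCl2·glyme (10 mol%), 2,2′:6′,2″-terpyridine (10 mol%), DMA, rt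
Reagents that add atoms: none
Why: Zinc should insert into the primary C–I bond of 14 to give the zinc homoenolate 23, which neither β-eliminates nor attacks esters; transmetalation to the terpyridine–nickel(I) centre then gives an alkylnickel species that abstracts bromine from 22 to form a delocalised penta-2,4-diynyl radical, and radical capture at nickel followed by reductive elimination from nickel(III) forms the C(sp3)–C(sp3) bond between C3 and C4 of the acyl chain. The closest known reaction type is the nickel/terpyridine-catalysed Negishi alkyl–alkyl cross-coupling of alkylzinc halides with propargylic bromides. No ring is closed and no stereocentre is formed. The selectivity needed is bond formation at the propargylic CH2 terminus and not at the allenic (C6) or cumulenic (C8) positions of the radical; it should be secured because CH2 is the only unsubstituted primary terminus, because coupling there keeps the conjugated diyne, and because nickel, unlike copper or palladium, does not favour SN2′ delivery to propargylic electrophiles. Chemoselectivity rests on the mildness of the organozinc, which should leave the ester, both furan rings and both diynes untouched, and on the tridentate ligand, which suppresses β-hydride elimination.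

Compound list
1 | furan | c1ccoc1 | starting material
2 | 1-bromo-4-chlorobutane | ClCCCCBr | starting material
3 | 2-furyllithium | [Li]c1ccco1 | intermediate
4 | 2-(4-chlorobutyl)furan | ClCCCCc1ccco1 | intermediate
5 | 2-(hex-5-yn-1-yl)furan | C#CCCCCc1ccco1 | intermediate
6 | prop-2-yn-1-ol | C#CCO | starting material
7 | 1-bromododecane | BrCCCCCCCCCCCC | starting material
8 | dilithiated prop-2-yn-1-ol (lithium 3-lithioprop-2-yn-1-olate) | [Li]C#CCO[Li] | intermediate
9 | pentadec-2-yn-1-ol | OCC#CCCCCCCCCCCCC | intermediate
10 | pentadec-14-yn-1-ol | OCCCCCCCCCCCCCC#C | intermediate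
11 | 15-bromopentadec-14-yn-1-ol | OCCCCCCCCCCCCCC#CBr | intermediate
12 | 21-(furan-2-yl)henicosa-14,16-diyn-1-ol | OCCCCCCCCCCCCCC#CC#CCCCCc1ccco1 | intermediate
13 | 3-iodopropanoic acid | OC(=O)CCI | starting material
14 | 21-(furan-2-yl)henicosa-14,16-diyn-1-yl 3-iodopropanoate | ICCC(=O)OCCCCCCCCCCCCCC#CC#CCCCCc1ccco1 | intermediate
15 | 2-bromofuran | Brc1ccco1 | starting material
16 | 1,11-dibromoundecane | BrCCCCCCCCCCCBr | starting material
17 | 2-furylmagnesium bromide | Br[Mg]c1ccco1 | intermediate
18 | 2-(11-bromoundecyl)furan | BrCCCCCCCCCCCc1ccco1 | intermediate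
19 | 2-(tridec-12-yn-1-yl)furan | C#CCCCCCCCCCCCc1ccco1 | intermediate
20 | 3-bromoprop-2-yn-1-ol | OCC#CBr | intermediate
21 | 16-(furan-2-yl)hexadeca-2,4-diyn-1-ol | OCC#CC#CCCCCCCCCCCCc1ccco1 | intermediate
22 | 2-(16-bromohexadeca-12,14-diyn-1-yl)furan | BrCC#CC#CCCCCCCCCCCCc1ccco1 | intermediate
23 | {3-[21-(furan-2-yl)henicosa-14,16-diyn-1-yloxy]-3-oxopropyl}zinc iodide (β-zincio ester) | I[Zn]CCC(=O)OCCCCCCCCCCCCCC#CC#CCCCCc1ccco1 | intermediate
24 | 21-(furan-2-yl)henicosa-14,16-diyn-1-yl 19-(furan-2-yl)nonadeca-5,7-diynoate | O=C(CCCC#CC#CCCCCCCCCCCCc1ccco1)OCCCCCCCCCCCCCC#CC#CCCCCc1ccco1 | target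

Total step count: 13.
Longest linear sequence: 6 steps (steps 3, 4, 5, 6, 7 and 13, from prop-2-yn-1-ol to the target).

Steps most likely to fail

1. Step 13. The delocalised pentadiynyl radical may be captured at its allenic position (loss of regiocontrol), the bromide may homodimerise by radical coupling, or low-valent nickel may oligomerise the diynes. The fallback gives up the C3–C4 coupling and builds the acid diyne first; it sets out from alkyne 19 and alcohol 12. Commercial hex-5-ynoic acid would be brominated (NBS, AgNO3 cat., acetone) to 6-bromohex-5-ynoic acid F1. Cadiot–Chodkiewicz coupling of F1 with 19 (CuCl cat., NH2OH·HCl, n-BuNH2, aqueous MeOH) should give 19-(furan-2-yl)nonadeca-5,7-diynoic acid F2. Steglich esterification of F2 with 12 (DCC, DMAP cat., CH2Cl2) comes back to the route at target 24.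

2. Step 12. The penta-2,4-diynyl bromide may decompose or polymerise while it is separated from triphenylphosphine oxide, and phosphine may add to the activated diyne. The fallback is phosphorus-free and sets out from diynol 21. MsCl and Et3N in CH2Cl2 at −20 °C should give 16-(furan-2-yl)hexadeca-2,4-diyn-1-yl methanesulfonate F3, which after extractive work-up is treated without chromatography with LiBr in acetone at 0 °C. This SN2 displacement comes back to the route at bromide 22, which is used at once.

3. Step 7. Base-induced E1cB loss of HI during carbodiimide activation may give the acrylate in place of the β-iodo ester. The fallback separates acylation from introduction of iodine and sets out from alcohol 12. 3-Bromopropanoyl chloride and 2,6-lutidine in CH2Cl2 at −20 °C should give 21-(furan-2-yl)henicosa-14,16-diyn-1-yl 3-bromopropanoate F4. Finkelstein exchange (NaI, acetone, rt) comes back to the route at iodide 14.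

Further compounds
F1 | step 13 | 6-bromohex-5-ynoic acid | OC(=O)CCCC#CBr
F2 | step 13 | 19-(furan-2-yl)nonadeca-5,7-diynoic acid | OC(=O)CCCC#CC#CCCCCCCCCCCCc1ccco1
F3 | step 12 | 16-(furan-2-yl)hexadeca-2,4-diyn-1-yl methanesulfonate | CS(=O)(=O)OCC#CC#CCCCCCCCCCCCc1ccco1
F4 | step 7 | 21-(furan-2-yl)henicosa-14,16-diyn-1-yl 3-bromopropanoate | BrCCC(=O)OCCCCCCCCCCCCCC#CC#CCCCCc1ccco1
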